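**Assumption:** the SMILES encodes the fisetinidol unit as (2R,3S,4S), i.e. 2,3-trans-3,4-trans (4α), joined C4→C8 to (2R,3S)-(+)-catechin; flavan numbering is used throughout.

## Retrosynthetic overview

1. Target ⇐ global O-debenzylation of an octa-O-benzyl dimer whose upper 3-OH and 4-H come from hydroboration of a 4-(catechin-8-yl)flav-3-ene, anti to the 2-aryl group.
2. The upper pyran (C) ring ⇐ oxa-6π electrocyclization of a styryl o-quinone methide, generated in situ from the 1,2-adduct of an 8-metallated perbenzyl catechin and a 2'-O-Boc-2'-hydroxychalcone.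
3. Fragments: 8-bromo-penta-O-benzylcatechin from (+)-catechin (lower unit and its two stereocentres bought), and the chalcone from two commercial achiral aromatics.
4. Ring order: lower A/C/B rings and upper A and B rings are purchased; the upper C ring is formed last, then C3/C4 are set relative to C2.

## Route

**Step 1**
Reactants: 1, (+)-catechin
Product: 2, 5,7,3',4'-tetra-O-benzyl-(+)-catechin [(2R,3S)-5,7-bis(benzyloxy)-2-[3,4-bis(benzyloxy)phenyl]chroman-3-ol]
Conditions: BnBr (4.4 equiv), K2CO3, DMF, 0 °C → rt, N2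
Reagents that add atoms: benzyl bromide, BrCc1ccccc1
Why: Williamson etherification of the four phenols with a weak base leaves the secondary 3-OH free and does not open the C-ring, so C2/C3 are untouched.

**Step 2**
Reactants: 2, tetra-O-benzylcatechin
Product: 3, 8-bromo-5,7,3',4'-tetra-O-benzylcatechin
Conditions: NBS (1.0 equiv), CH2Cl2, −78 °C → rt
Reagents that add atoms: N-bromosuccinimide, O=C1CCC(=O)N1Br
Why: electrophilic aromatic bromination of the phloroglucinol-type A-ring is selective for C8 in tetra-O-benzyl flavan-3-ols; no stereocentre is involved.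

**Step 3**
Reactants: 3, 8-bromo-tetra-O-benzylcatechin
Product: 4, 8-bromo-3,5,7,3',4'-penta-O-benzylcatechin [(2R,3S)-3,5,7-tris(benzyloxy)-2-[3,4-bis(benzyloxy)phenyl]-8-bromochroman]
Conditions: NaH, BnBr, DMF, 0 °C → rt
Reagents that add atoms: benzyl bromide, BrCc1ccccc1
Why: Williamson O-benzylation of the 3-OH removes the only acidic proton before lithiation and keeps a lower-unit alkoxide from intercepting the Boc group in step 6.

**Step 4**
Reactants: 5, 4'-benzyloxy-2'-hydroxyacetophenone; 6, 3,4-bis(benzyloxy)benzaldehyde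
Product: 7, (E)-1-[4-(benzyloxy)-2-hydroxyphenyl]-3-[3,4-bis(benzyloxy)phenyl]prop-2-en-1-one (2'-hydroxychalcone)
Conditions: KOH (aq), EtOH/THF, rt
Reagents that add atoms: none
Why: Claisen–Schmidt aldol condensation gives the (E)-chalcone, which carries the whole upper-unit carbon skeleton.

**Step 5**
Reactants: 7, 2'-hydroxychalcone
Product: 8, (E)-5-(benzyloxy)-2-[3-(3,4-bis(benzyloxy)phenyl)acryloyl]phenyl tert-butyl carbonate (2'-O-Boc chalcone)
Conditions: Boc2O, DMAP (cat.), i-Pr2NEt, CH2Cl2, 0 °C → rt
Reagents that add atoms: di-tert-butyl dicarbonate, CC(C)(C)OC(=O)OC(=O)OC(C)(C)C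
Why: O-acylation masks the acidic phenol for the organometallic step and installs the group that later triggers quinone methide formation.

**Step 6 (key step)**
Reactants: 4, 8-bromo-penta-O-benzylcatechin; 8, 2'-O-Boc chalcone
Product: 9, 7-(benzyloxy)-2-[3,4-bis(benzyloxy)phenyl]-4-[(2R,3S)-3,5,7-tris(benzyloxy)-2-[3,4-bis(benzyloxy)phenyl]chroman-8-yl]-2H-chromene, as the (2S)/(2R) epimer pair; the (2S) epimer is the one needed
Conditions: 4, n-BuLi, THF, −78 °C; anhydrous CeCl3, −78 °C; then 8, −78 °C → rt (→ 40 °C if needed)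
Reagents that add atoms: none
Why: Br/Li exchange and organocerium 1,2-addition give a tertiary alkoxide that takes the neighbouring Boc group, the freed phenoxide expels tert-butyl carbonate to give a styryl o-quinone methide (Pettus-type generation), and this closes by thermal oxa-6π electrocyclization to the 2H-chromene; C2 is created here with only the remote catechin stereocentres to bias it, so roughly 1:1 epimers are assumed and both are carried forward.

**Step 7**
Reactants: 9, 4-(catechin-8-yl)flav-3-ene (epimer pair)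
Product: 10, (2R,3S,4S)-7-(benzyloxy)-2-[3,4-bis(benzyloxy)phenyl]-4-[(2R,3S)-3,5,7-tris(benzyloxy)-2-[3,4-bis(benzyloxy)phenyl]chroman-8-yl]chroman-3-ol, separated by chromatography from the (2S,3R,4R)-upper-unit diastereomer that arises from (2R)-9
Conditions: BH3·THF, THF, 0 °C → rt; then NaOH, H2O2, 0 °C → rt; silica chromatography
Reagents that add atoms: hydrogen peroxide, OO (source of the C3 oxygen; borane supplies only H)
Why: hydroboration–oxidation puts boron on C3 and hydrogen on C4 in a syn addition from the face opposite the C2 aryl, so 3-OH is trans to the 2-aryl and the 4-aryl is trans to 3-OH (all-equatorial 2,3-trans-3,4-trans), with oxidation retaining configuration.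

**Step 8**
Reactants: 10, octa-O-benzyl dimer
Product: 11, fisetinidol-(4α,8)-catechin (target)
Conditions: H2 (1 atm), Pd(OH)2/C, THF/MeOH/H2O, rt; Sephadex LH-20
Reagents that add atoms: none
Why: hydrogenolysis removes the seven aryl and one alkyl benzyl ethers under neutral conditions that leave the C2–O1 bonds, the interflavan bond and all five stereocentres intact.

## Compound list

1 | (+)-catechin | Oc1cc(O)c2c(c1)O[C@H](c1ccc(O)c(O)c1)[C@@H](O)C2 | starting material
2 | 5,7,3',4'-tetra-O-benzyl-(+)-catechin | C(c1ccccc1)Oc1cc(OCc3ccccc3)c2c(c1)O[C@H](c1ccc(OCc3ccccc3)c(OCc3ccccc3)c1)[C@@H](O)C2 | intermediate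
3 | 8-bromo-5,7,3',4'-tetra-O-benzylcatechin | C(c1ccccc1)Oc1cc(OCc3ccccc3)c2c(c1Br)O[C@H](c1ccc(OCc3ccccc3)c(OCc3ccccc3)c1)[C@@H](O)C2 | intermediate
4 | 8-bromo-3,5,7,3',4'-penta-O-benzylcatechin | C(c1ccccc1)Oc1cc(OCc3ccccc3)c2c(c1Br)O[C@H](c1ccc(OCc3ccccc3)c(OCc3ccccc3)c1)[C@@H](OCc1ccccc1)C2 | intermediate
5 | 4'-benzyloxy-2'-hydroxyacetophenone | CC(=O)c1ccc(OCc2ccccc2)cc1O | starting material
6 | 3,4-bis(benzyloxy)benzaldehyde | O=Cc1ccc(OCc2ccccc2)c(OCc2ccccc2)c1 | starting material
7 | (E)-2'-hydroxy-4',3,4-tris(benzyloxy)chalcone | O=C(/C=C/c1ccc(OCc2ccccc2)c(OCc2ccccc2)c1)c1ccc(OCc2ccccc2)cc1O | intermediate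
8 | 2'-O-Boc chalcone | O=C(/C=C/c1ccc(OCc2ccccc2)c(OCc2ccccc2)c1)c1ccc(OCc2ccccc2)cc1OC(=O)OC(C)(C)C | intermediate
9 | 4-(penta-O-benzylcatechin-8-yl)-7,3',4'-tris(benzyloxy)flav-3-ene, (2S) epimer shown; formed with its (2R) epimer | C(c1ccccc1)Oc1ccc2c(c1)O[C@H](c1ccc(OCc3ccccc3)c(OCc3ccccc3)c1)C=C2c1c(OCc3ccccc3)cc(OCc3ccccc3)c2c1O[C@H](c1ccc(OCc3ccccc3)c(OCc3ccccc3)c1)[C@@H](OCc1ccccc1)C2 | intermediate
10 | octa-O-benzyl fisetinidol-(4α,8)-catechin (upper 3-OH free) | C(c1ccccc1)Oc1ccc2c(c1)O[C@H](c1ccc(OCc3ccccc3)c(OCc3ccccc3)c1)[C@@H](O)[C@@H]2c1c(OCc3ccccc3)cc(OCc3ccccc3)c2c1O[C@H](c1ccc(OCc3ccccc3)c(OCc3ccccc3)c1)[C@@H](OCc1ccccc1)C2 | intermediate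
11 | fisetinidol-(4α,8)-catechin | Oc1ccc2c(c1)O[C@H](c1ccc(O)c(O)c1)[C@@H](O)[C@@H]2c1c(O)cc(O)c2c1O[C@H](c1ccc(O)c(O)c1)[C@@H](O)C2 | target

## Summary

**Total steps:** 8

**Longest linear sequence:** 6 (steps 1, 2, 3, 6, 7, 8 from (+)-catechin)

**Steps most likely to fail:**

1. **Step 6.** The hindered aryl-metal may add 1,4 or attack the Boc group, and the ring closure has no real facial bias at C2, so at best about half the material enters the target series. Fallback: take the upper-unit stereocentres from the chiral pool instead. (+)-Taxifolin is tri-O-benzylated, its 5-OH is removed via the triflate and Pd/formate reduction, NaBH4 gives the 2,3-trans-flavan-3,4-diol, and TMSOTf- or TiCl4-mediated Friedel–Crafts coupling with 2 at C8 gives the 4α product under C3 control.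

2. **Step 7.** The trisubstituted, diaryl-flanked C3=C4 bond is hindered, and the β-alkoxyborane could ring-open. Fallback: make the isomeric 4-aryl-4H-chromene (flav-2-ene) by Friedel–Crafts addition of 2 to 7,3',4'-tris(benzyloxy)flavylium salt. Its less hindered enol-ether C2=C3 bond is then hydroborated anti to the C4 aryl, which gives the same 2,3-trans-3,4-trans array.

3. **Step 8.** Eight benzyl ethers may cleave incompletely, and the free polyphenol is air-sensitive. Fallback: rebuild the route with MOM ethers on all phenols and finish with HCl/MeOH, which the acid-stable 5-deoxy interflavan bond should tolerate.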